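The data come from a simulation on assumed constants, and the scatter is random.

Temperature reaches X in these flasks by way of a small dissolved pool, and the two earlier runs let us weigh it. Solid J passes into solution as Q, solid Z as L, and Q with L gives X.

| setting | birch | cedar | dusk | midnight |
|---|---|---|---|---|
| J | 0.011 M | 0.011 M | 0.011 M | 0.011 M |
| Z | 0.042 M | 0.055 M | 0.0330 M | 0.0500 M |
| temperature | −10 °C | 12 °C |  |  |
| remark | run made earlier | run made earlier | at 20 °C until 40 h, from then on at −20 °C | at −20 °C throughout |
| time |  |  | 5.0 d | 15 d |

| run | time / d | X / % | J / % |
|---|---|---|---|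
| birch | 3.00 | 26.4 | 69.9 |
| birch | 8.00 | 75.2 | 21.3 |
| birch | 12.0 | 100.1 | 0 |
| birch | 20.0 | 100.2 | 0.4 |
| cedar | 0.417 | 5.4 | 92.7 |
| cedar | 0.833 | 14.4 | 84.1 |
| cedar | 2.00 | 37.1 | 60.9 |
| cedar | 5.00 | 97.6 | 0.8 |

(each reading ± 0.3 percentage points)

- the flask that ends with the higher amount of X, in percent of the J charged, or "neither" when 2 percentage points or less lies between them (dusk / midnight / neither)
- final X, as a percentage of the J charged, in dusk
- final X, as a percentage of the J charged, in midnight

- what is said of X includes D
- J, Z, D is a solid; its amount is given per volume of the solution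
- on the list of suspects stand: D <-> X; Z <-> L; J <-> Q; Q + L -> X
- at the start none of Z is in solution
- at the start none of J is in solution
- what has only dissolved of J counts as not reacted

In both runs X climbs along a straight line, so each run has one pace, zero order in J: birch gives 0.0976 d⁻¹ of the charge, cedar 0.200 d⁻¹. What J and X together fall short of the charge we read as the Q pool: 0.0360 in birch, 0.0175 in cedar. Here is the oddity: cedar runs twice as fast as birch on half the pool.

Divide pace by pool and it clears. Each unit of Q turns over at 2.71 d⁻¹ in birch and 11.4 d⁻¹ in cedar, which lie 0.624 powers of ten apart. In a steady state the pace also equals the refill from solid J, and we take that refill as falling straight with the pool. The two runs then give a refill constant of 5.52 d⁻¹ and a ceiling of 0.0537.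

We assume L stays much the same. Taking turnover as an activated step, straight in the inverse of the absolute temperature, −20 °C lies 0.512 of the birch-to-cedar step beyond birch, so turnover drops by 0.319 powers of ten to 1.30 d⁻¹. Balancing refill against turnover gives a pool of 0.0435 and the cold pace 0.0565 d⁻¹, the fraction of the charge made into X per day in the steady state at that temperature. The same scale upward gives 0.227 d⁻¹ at 20 °C. Taking off the delays where the straight lines of cedar and birch start, we reckon 54.2 % for dusk and 83.0 % for midnight.

The forecast, resting on “X rising linearly while solid J falls”, says midnight, with 61 % in dusk and 95 % in midnight. The simulation gives midnight, with 53.7 % in dusk and 81.5 % in midnight.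

    D ⇌ X, rate k1*(cs1 - [X]) while solid is left; crystals form when [X] > cs1 (solubility = 7.90 mM, k = 0.108 min⁻¹)
    Z ⇌ L, rate k2*(cs2 - [L]) while solid is left; crystals form when [L] > cs2 (solubility = 3.00 mM, k = 0.00260 min⁻¹)
    J ⇌ Q, rate k3*(cs3 - [Q]) while solid is left; crystals form when [Q] > cs3 (solubility = 0.500 mM, k = 0.00474 min⁻¹)
    Q + L → X (k = 5.89 L mol⁻¹ min⁻¹, Ea = 43.0 kJ mol⁻¹)
    (constants at 20 °C)

Midnight's second half runs at 0.0553 d⁻¹, a little slower than our cold pace, which rests on pools read as small differences. Midnight ends above dusk mainly because of the difference in time: held to the time of dusk, midnight gives 26.2 % against 81.5 %. Now read dusk later, at 12 d. Its 53.7 % plus the cold pace over the added days gives 93.2 %, and the computed flask gives 92.4 %.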